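**Strategy.** The fourteen-membered carbocycle (C1–C14) is disconnected at C11–C12. The secondary C11 carbinol lies next to C12, the methyl- and oxygen-bearing ring atom that is also the alkoxy carbon of the seven-membered lactone, so this pair is treated as a masked allylic alcohol in which C12 carries an exocyclic methylene (later the C20 methyl). One chromium/nickel-mediated addition of a C12 alkenyl iodide to a C11 aldehyde then forms C11–C12, closes the macrocycle and creates the C11 stereocentre. Its precursor is an open-chain C11 aldehyde with C7 acetate, C8 silyl ether, E-C3=C4 alkene, C1 isopropenyl group and a terminal 2-iodoalkene (C12). Directed epoxidation and hydride opening later convert the methylene into the C12 methyl carbinol.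

Key step: step 15

Assumption: (R)-lavandulol, (2R,5R)-2-tert-butyl-5-methyl-1,3-dioxolan-4-one and 1-iodo-3-[(4-methoxybenzyl)oxy]propane are taken as purchasable; macrocycles are named with cembrane numbering (ring C1–C14, C15–C17 on C1, C18 on C4, C19 on C8, C20 on C12).

Step 1
Reactants: 1 (R)-lavandulol
Product: 2 (R)-lavandulyl bromide
Conditions: CBr4, PPh3, CH2Cl2, 0 °C
Reagents that add atoms: carbon tetrabromide, BrC(Br)(Br)Br
Why: Appel bromination of the primary alcohol runs through an alkoxyphosphonium salt under neutral conditions, so the C1 stereocentre and both alkenes are untouched.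

Step 2
Reactants: 2 (R)-lavandulyl bromide; 3 2,3-dibromopropene
Product: 5 (5R)-2-bromo-8-methyl-5-(prop-1-en-2-yl)nona-1,7-diene, via lavandulylmagnesium bromide 4 (not isolated)
Conditions: Mg, THF, 40 °C; then 3, CuI (5 mol%), THF, −20 °C to rt
Reagents that add atoms: none
Why: Grignard formation and copper-catalysed allylic substitution on 2,3-dibromopropene add C13, C12 and C20, since SN2 and SN2′ attack give the same 2-bromoallyl product and the alkenyl bromide does not react.

Step 3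
Reactants: 5 (5R)-2-bromo-8-methyl-5-(prop-1-en-2-yl)nona-1,7-diene
Product: 7 (5R)-2-iodo-8-methyl-5-(prop-1-en-2-yl)nona-1,7-diene, via alkenyllithium 6 (not isolated)
Conditions: t-BuLi (2.1 equiv), Et2O, −78 °C; then I2, −78 to 0 °C
Reagents that add atoms: iodine, I-I
Why: Bromine–lithium exchange at the alkenyl bromide outruns any deprotonation at −78 °C, and iodine traps the alkenyllithium to give the iodide needed for nickel insertion in step 15.

Step 4
Reactants: 7 (5R)-2-iodo-8-methyl-5-(prop-1-en-2-yl)nona-1,7-diene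
Product: 8 (2E,5R)-8-iodo-2-methyl-5-(prop-1-en-2-yl)nona-2,8-dien-1-ol
Conditions: SeO2 (0.3 equiv), t-BuOOH, CH2Cl2, 0 °C to rt
Reagents that add atoms: tert-butyl hydroperoxide, CC(C)(C)OO; selenium dioxide, O=[Se]=O
Why: Catalytic SeO2 allylic oxidation (ene reaction then [2,3]-sigmatropic shift) attacks the electron-rich trisubstituted alkene and oxidises its E-methyl group, so C5 becomes CH2OH with the E geometry of C3=C4 fixed while the isopropenyl and iodoalkene groups react far more slowly.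

Step 5
Reactants: 8 (2E,5R)-8-iodo-2-methyl-5-(prop-1-en-2-yl)nona-2,8-dien-1-ol
Product: 9 (2E,5R)-1-bromo-8-iodo-2-methyl-5-(prop-1-en-2-yl)nona-2,8-diene
Conditions: CBr4, PPh3, CH2Cl2, −20 °C
Reagents that add atoms: carbon tetrabromide, BrC(Br)(Br)Br
Why: Appel bromination converts the primary allylic alcohol into the bromide by direct SN2 displacement, without allylic transposition or loss of the E geometry.

Step 6
Reactants: 10 (2R,5R)-2-tert-butyl-5-methyl-1,3-dioxolan-4-one; 11 1-iodo-3-[(4-methoxybenzyl)oxy]propane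
Product: 13 (2R,5S)-2-tert-butyl-5-{3-[(4-methoxybenzyl)oxy]propyl}-5-methyl-1,3-dioxolan-4-one, via lithium enolate 12 (not isolated)
Conditions: LDA, THF, −78 °C; then 11, DMPU, −78 to −30 °C
Reagents that add atoms: none
Why: Enolate alkylation of the lactic-acid-derived dioxolanone (self-regeneration of stereocentres) brings the electrophile in trans to the tert-butyl group, which sets the quaternary C8 centre as S.

Step 7
Reactants: 13 (2R,5S)-2-tert-butyl-5-{3-[(4-methoxybenzyl)oxy]propyl}-5-methyl-1,3-dioxolan-4-one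
Product: 14 (2S)-2-hydroxy-N-methoxy-5-[(4-methoxybenzyl)oxy]-N,2-dimethylpentanamide
Conditions: MeNH(OMe)·HCl, AlMe3, CH2Cl2, 0 °C to rt
Reagents that add atoms: N,O-dimethylhydroxylamine hydrochloride, CNOC.Cl
Why: Weinreb aminolysis with the aluminium amide opens the acylal-type lactone at its carbonyl, and the released hemiacetal loses pivalaldehyde to give the tertiary alcohol with C8 unchanged.

Step 8
Reactants: 14 (2S)-2-hydroxy-N-methoxy-5-[(4-methoxybenzyl)oxy]-N,2-dimethylpentanamide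
Product: 15 (2S)-N-methoxy-5-[(4-methoxybenzyl)oxy]-N,2-dimethyl-2-[(triethylsilyl)oxy]pentanamide
Conditions: Et3SiOTf, 2,6-lutidine, CH2Cl2, −78 to 0 °C
Reagents that add atoms: triethylsilyl triflate, CC[Si](CC)(CC)OS(=O)(=O)C(F)(F)F
Why: Silylation with a silyl triflate and a hindered base masks the tertiary C8 hydroxyl, which otherwise would be deprotonated in step 10 and would form a lactol with the C11 aldehyde.

Step 9
Reactants: 15 (2S)-N-methoxy-5-[(4-methoxybenzyl)oxy]-N,2-dimethyl-2-[(triethylsilyl)oxy]pentanamide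
Product: 16 (3S)-6-[(4-methoxybenzyl)oxy]-3-methyl-3-[(triethylsilyl)oxy]hexan-2-one
Conditions: MeMgBr, THF, 0 °C
Reagents that add atoms: methylmagnesium bromide, C[Mg]Br
Why: Weinreb ketone synthesis stops at the methyl ketone because the chelated tetrahedral intermediate survives until work-up, and the new methyl group is C6.

Step 10
Reactants: 16 (3S)-6-[(4-methoxybenzyl)oxy]-3-methyl-3-[(triethylsilyl)oxy]hexan-2-one; 9 (2E,5R)-1-bromo-8-iodo-2-methyl-5-(prop-1-en-2-yl)nona-2,8-diene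
Product: 18 (4S,8E,11R)-14-iodo-1-[(4-methoxybenzyl)oxy]-4,8-dimethyl-11-(prop-1-en-2-yl)-4-[(triethylsilyl)oxy]pentadeca-8,14-dien-5-one, via lithium enolate 17 (not isolated)
Conditions: LDA (0.95 equiv), THF, −78 °C; then 9, DMPU, −78 to −40 °C
Reagents that add atoms: none
Why: Enolate alkylation forms C5–C6, because the ketone can enolise only toward its methyl group (C8 is quaternary) and the lithium enolate displaces the primary allylic bromide by SN2 with the alkene position and geometry intact and without exposing the alkenyl iodide to strong base.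

Step 11
Reactants: 18 (4S,8E,11R)-14-iodo-1-[(4-methoxybenzyl)oxy]-4,8-dimethyl-11-(prop-1-en-2-yl)-4-[(triethylsilyl)oxy]pentadeca-8,14-dien-5-one
Product: 19 (4S,5R,8E,11R)-14-iodo-1-[(4-methoxybenzyl)oxy]-4,8-dimethyl-11-(prop-1-en-2-yl)-4-[(triethylsilyl)oxy]pentadeca-8,14-dien-5-ol
Conditions: (S)-2-methyl-CBS-oxazaborolidine (0.5 equiv), catecholborane, toluene, −78 to −40 °C
Reagents that add atoms: none
Why: Corey–Bakshi–Shibata reduction sets C7 as R under reagent control, the (S)-oxazaborolidine reading the tertiary C8 group as large and the C6 methylene as small, while catecholborane does not hydroborate the alkenes.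

Step 12
Reactants: 19 (4S,5R,8E,11R)-14-iodo-1-[(4-methoxybenzyl)oxy]-4,8-dimethyl-11-(prop-1-en-2-yl)-4-[(triethylsilyl)oxy]pentadeca-8,14-dien-5-ol
Product: 20 (4S,5R,8E,11R)-14-iodo-1-[(4-methoxybenzyl)oxy]-4,8-dimethyl-11-(prop-1-en-2-yl)-4-[(triethylsilyl)oxy]pentadeca-8,14-dien-5-yl acetate
Conditions: Ac2O, 4-(dimethylamino)pyridine, pyridine, CH2Cl2, rt
Reagents that add atoms: acetic anhydride, CC(=O)OC(C)=O
Why: Nucleophile-catalysed acetylation protects the hindered C7 hydroxyl with a group that survives the oxidations and the ring closure and is removed by the hydride of step 18.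

Step 13
Reactants: 20 (4S,5R,8E,11R)-14-iodo-1-[(4-methoxybenzyl)oxy]-4,8-dimethyl-11-(prop-1-en-2-yl)-4-[(triethylsilyl)oxy]pentadeca-8,14-dien-5-yl acetate
Product: 21 (4S,5R,8E,11R)-1-hydroxy-14-iodo-4,8-dimethyl-11-(prop-1-en-2-yl)-4-[(triethylsilyl)oxy]pentadeca-8,14-dien-5-yl acetate
Conditions: DDQ, CH2Cl2/pH 7 buffer, 0 °C
Reagents that add atoms: none
Why: Oxidative cleavage of the 4-methoxybenzyl ether (benzylic hydride abstraction then hydrolysis) frees only the C11 alcohol and leaves silyl ether, acetate, alkenes and alkenyl iodide alone.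

Step 14
Reactants: 21 (4S,5R,8E,11R)-1-hydroxy-14-iodo-4,8-dimethyl-11-(prop-1-en-2-yl)-4-[(triethylsilyl)oxy]pentadeca-8,14-dien-5-yl acetate
Product: 22 (4S,5R,8E,11R)-14-iodo-4,8-dimethyl-1-oxo-11-(prop-1-en-2-yl)-4-[(triethylsilyl)oxy]pentadeca-8,14-dien-5-yl acetate
Conditions: Dess–Martin periodinane, pyridine, CH2Cl2, rt
Reagents that add atoms: none
Why: Dess–Martin oxidation gives the C11 aldehyde under buffered, non-basic conditions, and the adjacent C10 methylene has no stereocentre to lose.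

Step 15
Reactants: 22 (4S,5R,8E,11R)-14-iodo-4,8-dimethyl-1-oxo-11-(prop-1-en-2-yl)-4-[(triethylsilyl)oxy]pentadeca-8,14-dien-5-yl acetate
Product: 24 (1R,3E,7R,8S,11R)-7-acetoxy-8-(triethylsilyloxy)cembra-3,12(20),15(17)-trien-11-ol, via alkenylchromium dichloride 23 (not isolated)
Conditions: CrCl2 (divalent chromium, 6 equiv), NiCl2 (divalent nickel, 0.2 equiv), N-[2-(4-isopropyl-4,5-dihydrooxazol-2-yl)-6-methylphenyl]methanesulfonamide (antipode matched to Si-face attack, 6.5 equiv), Et3N, THF, 22 added slowly to 0.002 M, rt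
Reagents that add atoms: none
Why: Nozaki–Hiyama–Kishi reaction: zerovalent nickel, formed from NiCl2 by CrCl2, inserts into the C12–I bond and passes the alkenyl group to trivalent chromium, and the alkenylchromium 23 adds to the C11 aldehyde through a chromium-alkoxide transition state. The closest known reaction type is the chromium/nickel-mediated macrocyclisation of 2-iodo-1-alkenes onto aldehydes to give macrocyclic 2-methylene carbinols. The fourteen-membered ring closes as a 14-exo-trig carbonyl addition under high dilution. The new C11 stereocentre (11R, Si-face attack on the aldehyde) is placed under reagent control by the chromium-bound chiral oxazoline sulfonamide, because C8 and C1 are too remote for dependable substrate control. The step needs chemoselectivity for one C(sp2)–I bond and one aldehyde and ring closure in preference to oligomerisation; the substrate secures this with a single iodide, a single aldehyde without an adjacent stereocentre, spectator groups (acetate, silyl ether, unactivated alkenes) that organochromium species do not touch, and an E-alkene and quaternary C8 that restrict the chain.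

Step 16
Reactants: 24 (1R,3E,7R,8S,11R)-7-acetoxy-8-(triethylsilyloxy)cembra-3,12(20),15(17)-trien-11-ol
Product: 25 (1R,3E,7R,8S,11R,12S)-7-acetoxy-12,20-epoxy-8-(triethylsilyloxy)cembra-3,15(17)-dien-11-ol
Conditions: VO(acac)2 (5 mol%), t-BuOOH, CH2Cl2, 0 °C to rt
Reagents that add atoms: tert-butyl hydroperoxide, CC(C)(C)OO
Why: Vanadium-catalysed hydroxyl-directed epoxidation delivers oxygen from the C11 vanadate ester only to the adjacent 1,1-disubstituted alkene, and avoidance of A(1,2) strain between the C13 methylene on C12 and the C10 substituent on C11 places the new C12–O bond syn to the C11–O bond.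

Step 17
Reactants: 25 (1R,3E,7R,8S,11R,12S)-7-acetoxy-12,20-epoxy-8-(triethylsilyloxy)cembra-3,15(17)-dien-11-ol
Product: 26 (1R,3E,7R,8S,11R,12S)-7-acetoxy-12,20-epoxy-8,11-bis(triethylsilyloxy)cembra-3,15(17)-diene
Conditions: Et3SiCl, imidazole, 4-(dimethylamino)pyridine (cat.), DMF, rt
Reagents that add atoms: chlorotriethylsilane, CC[Si](Cl)(CC)CC
Why: Silylation masks the secondary C11 hydroxyl so that C7–OH can later be acetylated alone and only the tertiary C12–OH is free for lactonisation.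

Step 18
Reactants: 26 (1R,3E,7R,8S,11R,12S)-7-acetoxy-12,20-epoxy-8,11-bis(triethylsilyloxy)cembra-3,15(17)-diene
Product: 27 (1R,3E,7R,8S,11R,12R)-8,11-bis(triethylsilyloxy)cembra-3,15(17)-diene-7,12-diol
Conditions: LiAlH4, THF, 0 °C
Reagents that add atoms: none
Why: Hydride opens the spiro-epoxide by SN2 attack at its CH2 terminus (C20), which gives the C12 methyl carbinol with C12–O untouched, and the same reagent cleaves the C7 acetate while the silyl ethers stay in place at 0 °C.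

Step 19
Reactants: 27 (1R,3E,7R,8S,11R,12R)-8,11-bis(triethylsilyloxy)cembra-3,15(17)-diene-7,12-diol
Product: 28 (1R,3E,7R,8S,11R,12R)-7-acetoxy-8,11-bis(triethylsilyloxy)cembra-3,15(17)-dien-12-ol
Conditions: Ac2O, pyridine, 4-(dimethylamino)pyridine (cat.), CH2Cl2, 0 °C
Reagents that add atoms: acetic anhydride, CC(=O)OC(C)=O
Why: Acetylation takes the only secondary hydroxyl (C7), since the tertiary C12 hydroxyl next to the C11 silyl ether is acylated far more slowly under these conditions.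

Step 20
Reactants: 28 (1R,3E,7R,8S,11R,12R)-7-acetoxy-8,11-bis(triethylsilyloxy)cembra-3,15(17)-dien-12-ol
Product: 29 (1R,3S,4S,7R,8S,11R,12R)-7-acetoxy-3,4-epoxy-8,11-bis(triethylsilyloxy)cembr-15(17)-en-12-ol
Conditions: ent-Shi ketone (1,2:4,5-di-O-isopropylidene-β-L-erythro-2,3-hexodiulo-2,6-pyranose, 0.5 equiv), KHSO5 (as 2KHSO5·KHSO4·K2SO4), K2CO3, Bu4NHSO4, MeCN/CH2(OMe)2/aq. Na2B4O7, 0 °C
Reagents that add atoms: potassium peroxymonosulfate, [K+].[O-]S(=O)(=O)OO
Why: Shi epoxidation through the chiral dioxirane and a spiro transition state epoxidises the E-trisubstituted C3=C4 alkene with reagent-controlled facial selectivity (3S,4S from the L-fructose-derived ketone, the mirror image of the R,R sense of the D-fructose-derived one) and leaves the less nucleophilic isopropenyl group.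

Step 21
Reactants: 29 (1R,3S,4S,7R,8S,11R,12R)-7-acetoxy-3,4-epoxy-8,11-bis(triethylsilyloxy)cembr-15(17)-en-12-ol
Product: 31 (1R,3S,4S,7R,8S,11R,12R)-7-acetoxy-3,4-epoxy-12-hydroxy-8,11-bis(triethylsilyloxy)cembr-15(17)-en-16-al, via allylic alcohol 30 (not isolated)
Conditions: SeO2 (0.5 equiv), t-BuOOH, CH2Cl2, rt; then Dess–Martin periodinane, pyridine, CH2Cl2, rt
Reagents that add atoms: tert-butyl hydroperoxide, CC(C)(C)OO; selenium dioxide, O=[Se]=O
Why: SeO2 allylic oxidation now finds the isopropenyl group as the only alkene and oxidises its methyl group in preference to the C1 methine, and Dess–Martin oxidation of the crude primary allylic alcohol gives the enal without touching the tertiary hydroxyl.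

Step 22
Reactants: 31 (1R,3S,4S,7R,8S,11R,12R)-7-acetoxy-3,4-epoxy-12-hydroxy-8,11-bis(triethylsilyloxy)cembr-15(17)-en-16-al
Product: 32 (1R,3S,4S,7R,8S,11R,12R)-7-acetoxy-3,4-epoxy-12-hydroxy-8,11-bis(triethylsilyloxy)cembr-15(17)-en-16-oic acid
Conditions: NaClO2, NaH2PO4, 2-methyl-2-butene, t-BuOH/H2O, 0 °C to rt
Reagents that add atoms: sodium chlorite, [Na+].[O-]Cl=O
Why: Pinnick oxidation converts the enal into the acrylic acid at about pH 4 with an alkene scavenger for hypochlorous acid, conditions that leave epoxide, silyl ethers and acetate intact.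

Step 23
Reactants: 32 (1R,3S,4S,7R,8S,11R,12R)-7-acetoxy-3,4-epoxy-12-hydroxy-8,11-bis(triethylsilyloxy)cembr-15(17)-en-16-oic acid
Product: 34 (1R,3S,4S,7R,8S,11R,12R)-7-acetoxy-3,4-epoxy-8,11-bis(triethylsilyloxy)cembr-15(17)-en-16,12-olide, via mixed anhydride 33 (not isolated)
Conditions: 2,4,6-trichlorobenzoyl chloride, Et3N, THF, rt; then 4-(dimethylamino)pyridine, toluene, 0.002 M, 80 °C
Reagents that add atoms: none
Why: Yamaguchi lactonisation turns the mixed anhydride into an acylpyridinium ion that is attacked by the only free hydroxyl, the tertiary C12–OH, in a 7-exo-trig closure under high dilution.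

Step 24
Reactants: 34 (1R,3S,4S,7R,8S,11R,12R)-7-acetoxy-3,4-epoxy-8,11-bis(triethylsilyloxy)cembr-15(17)-en-16,12-olide
Product: 35 (1R,3S,4S,7R,8S,11R,12R)-7-acetoxy-3,4-epoxy-8,11-dihydroxycembr-15(17)-en-16,12-olide (CNP0174704.2)
Conditions: HF·pyridine, pyridine, THF, 0 °C to rt
Reagents that add atoms: none
Why: Fluoride-mediated desilylation under pyridine-buffered conditions removes both triethylsilyl groups without opening the epoxide, migrating the acetate or adding to the methylene lactone.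

**Compound list**

1 | (R)-lavandulol [(2R)-5-methyl-2-(prop-1-en-2-yl)hex-4-en-1-ol] | OC[C@@H](C(C)=C)CC=C(C)C | starting material
2 | (R)-lavandulyl bromide [(2R)-1-bromo-5-methyl-2-(prop-1-en-2-yl)hex-4-ene] | BrC[C@@H](C(C)=C)CC=C(C)C | intermediate
3 | 2,3-dibromopropene | C=C(Br)CBr | starting material
4 | (R)-lavandulylmagnesium bromide | Br[Mg]C[C@@H](C(C)=C)CC=C(C)C | intermediate
5 | (5R)-2-bromo-8-methyl-5-(prop-1-en-2-yl)nona-1,7-diene | C=C(Br)CC[C@@H](C(C)=C)CC=C(C)C | intermediate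
6 | (5R)-8-methyl-5-(prop-1-en-2-yl)nona-1,7-dien-2-yllithium | [Li]C(=C)CC[C@@H](C(C)=C)CC=C(C)C | intermediate
7 | (5R)-2-iodo-8-methyl-5-(prop-1-en-2-yl)nona-1,7-diene | C=C(I)CC[C@@H](C(C)=C)CC=C(C)C | intermediate
8 | (2E,5R)-8-iodo-2-methyl-5-(prop-1-en-2-yl)nona-2,8-dien-1-ol | C=C(I)CC[C@@H](C(C)=C)C/C=C(C)/CO | intermediate
9 | (2E,5R)-1-bromo-8-iodo-2-methyl-5-(prop-1-en-2-yl)nona-2,8-diene | C=C(I)CC[C@@H](C(C)=C)C/C=C(C)/CBr | intermediate
10 | (2R,5R)-2-tert-butyl-5-methyl-1,3-dioxolan-4-one (cis, from (R)-lactic acid) | C[C@H]1O[C@@H](C(C)(C)C)OC1=O | starting material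
11 | 1-iodo-3-[(4-methoxybenzyl)oxy]propane | ICCCOCc1ccc(OC)cc1 | starting material
12 | lithium (2R)-2-tert-butyl-5-methyl-1,3-dioxol-4-olate (enolate of 10) | CC1=C(O[Li])O[C@H](C(C)(C)C)O1 | intermediate
13 | (2R,5S)-2-tert-butyl-5-{3-[(4-methoxybenzyl)oxy]propyl}-5-methyl-1,3-dioxolan-4-one | C[C@@]1(CCCOCc2ccc(OC)cc2)O[C@@H](C(C)(C)C)OC1=O | intermediate
14 | (2S)-2-hydroxy-N-methoxy-5-[(4-methoxybenzyl)oxy]-N,2-dimethylpentanamide | CON(C)C(=O)[C@@](C)(O)CCCOCc1ccc(OC)cc1 | intermediate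
15 | (2S)-N-methoxy-5-[(4-methoxybenzyl)oxy]-N,2-dimethyl-2-[(triethylsilyl)oxy]pentanamide | CON(C)C(=O)[C@@](C)(O[Si](CC)(CC)CC)CCCOCc1ccc(OC)cc1 | intermediate
16 | (3S)-6-[(4-methoxybenzyl)oxy]-3-methyl-3-[(triethylsilyl)oxy]hexan-2-one | CC(=O)[C@@](C)(O[Si](CC)(CC)CC)CCCOCc1ccc(OC)cc1 | intermediate
17 | lithium (3S)-6-[(4-methoxybenzyl)oxy]-3-methyl-3-[(triethylsilyl)oxy]hex-1-en-2-olate (enolate of 16) | C=C(O[Li])[C@@](C)(O[Si](CC)(CC)CC)CCCOCc1ccc(OC)cc1 | intermediate
18 | (4S,8E,11R)-14-iodo-1-[(4-methoxybenzyl)oxy]-4,8-dimethyl-11-(prop-1-en-2-yl)-4-[(triethylsilyl)oxy]pentadeca-8,14-dien-5-one | C=C(I)CC[C@@H](C(C)=C)C/C=C(C)/CCC(=O)[C@@](C)(O[Si](CC)(CC)CC)CCCOCc1ccc(OC)cc1 | intermediate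
19 | (4S,5R,8E,11R)-14-iodo-1-[(4-methoxybenzyl)oxy]-4,8-dimethyl-11-(prop-1-en-2-yl)-4-[(triethylsilyl)oxy]pentadeca-8,14-dien-5-ol | C=C(I)CC[C@@H](C(C)=C)C/C=C(C)/CC[C@@H](O)[C@@](C)(O[Si](CC)(CC)CC)CCCOCc1ccc(OC)cc1 | intermediate
20 | (4S,5R,8E,11R)-14-iodo-1-[(4-methoxybenzyl)oxy]-4,8-dimethyl-11-(prop-1-en-2-yl)-4-[(triethylsilyl)oxy]pentadeca-8,14-dien-5-yl acetate | C=C(I)CC[C@@H](C(C)=C)C/C=C(C)/CC[C@@H](OC(C)=O)[C@@](C)(O[Si](CC)(CC)CC)CCCOCc1ccc(OC)cc1 | intermediate
21 | (4S,5R,8E,11R)-1-hydroxy-14-iodo-4,8-dimethyl-11-(prop-1-en-2-yl)-4-[(triethylsilyl)oxy]pentadeca-8,14-dien-5-yl acetate | C=C(I)CC[C@@H](C(C)=C)C/C=C(C)/CC[C@@H](OC(C)=O)[C@@](C)(O[Si](CC)(CC)CC)CCCO | intermediate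
22 | (4S,5R,8E,11R)-14-iodo-4,8-dimethyl-1-oxo-11-(prop-1-en-2-yl)-4-[(triethylsilyl)oxy]pentadeca-8,14-dien-5-yl acetate (seco C11 aldehyde; 1R, 3E, 7R acetate, 8S silyl ether, C12 iodoalkene) | C=C(I)CC[C@@H](C(C)=C)C/C=C(C)/CC[C@@H](OC(C)=O)[C@@](C)(O[Si](CC)(CC)CC)CCC=O | intermediate
23 | alkenylchromium dichloride of 22 (trivalent chromium on C12 in place of iodine) | Cl[Cr](Cl)C(=C)CC[C@@H](C(C)=C)C/C=C(C)/CC[C@@H](OC(C)=O)[C@@](C)(O[Si](CC)(CC)CC)CCC=O | intermediate
24 | (1R,3E,7R,8S,11R)-7-acetoxy-8-(triethylsilyloxy)cembra-3,12(20),15(17)-trien-11-ol | C=C1CC[C@@H](C(C)=C)C/C=C(C)/CC[C@@H](OC(C)=O)[C@@](C)(O[Si](CC)(CC)CC)CC[C@H]1O | intermediate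
25 | (1R,3E,7R,8S,11R,12S)-7-acetoxy-12,20-epoxy-8-(triethylsilyloxy)cembra-3,15(17)-dien-11-ol | C1O[C@@]12CC[C@@H](C(C)=C)C/C=C(C)/CC[C@@H](OC(C)=O)[C@@](C)(O[Si](CC)(CC)CC)CC[C@H]2O | intermediate
26 | (1R,3E,7R,8S,11R,12S)-7-acetoxy-12,20-epoxy-8,11-bis(triethylsilyloxy)cembra-3,15(17)-diene | C1O[C@@]12CC[C@@H](C(C)=C)C/C=C(C)/CC[C@@H](OC(C)=O)[C@@](C)(O[Si](CC)(CC)CC)CC[C@H]2O[Si](CC)(CC)CC | intermediate
27 | (1R,3E,7R,8S,11R,12R)-8,11-bis(triethylsilyloxy)cembra-3,15(17)-diene-7,12-diol | C[C@@]1(O)CC[C@@H](C(C)=C)C/C=C(C)/CC[C@@H](O)[C@@](C)(O[Si](CC)(CC)CC)CC[C@H]1O[Si](CC)(CC)CC | intermediate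
28 | (1R,3E,7R,8S,11R,12R)-7-acetoxy-8,11-bis(triethylsilyloxy)cembra-3,15(17)-dien-12-ol | C[C@@]1(O)CC[C@@H](C(C)=C)C/C=C(C)/CC[C@@H](OC(C)=O)[C@@](C)(O[Si](CC)(CC)CC)CC[C@H]1O[Si](CC)(CC)CC | intermediate
29 | (1R,3S,4S,7R,8S,11R,12R)-7-acetoxy-3,4-epoxy-8,11-bis(triethylsilyloxy)cembr-15(17)-en-12-ol | C[C@@]1(O)CC[C@@H](C(C)=C)C[C@@H]2O[C@@]2(C)CC[C@@H](OC(C)=O)[C@@](C)(O[Si](CC)(CC)CC)CC[C@H]1O[Si](CC)(CC)CC | intermediate
30 | (1R,3S,4S,7R,8S,11R,12R)-7-acetoxy-3,4-epoxy-8,11-bis(triethylsilyloxy)cembr-15(17)-ene-12,16-diol | C[C@@]1(O)CC[C@@H](C(CO)=C)C[C@@H]2O[C@@]2(C)CC[C@@H](OC(C)=O)[C@@](C)(O[Si](CC)(CC)CC)CC[C@H]1O[Si](CC)(CC)CC | intermediate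
31 | (1R,3S,4S,7R,8S,11R,12R)-7-acetoxy-3,4-epoxy-12-hydroxy-8,11-bis(triethylsilyloxy)cembr-15(17)-en-16-al | C[C@@]1(O)CC[C@@H](C(C=O)=C)C[C@@H]2O[C@@]2(C)CC[C@@H](OC(C)=O)[C@@](C)(O[Si](CC)(CC)CC)CC[C@H]1O[Si](CC)(CC)CC | intermediate
32 | (1R,3S,4S,7R,8S,11R,12R)-7-acetoxy-3,4-epoxy-12-hydroxy-8,11-bis(triethylsilyloxy)cembr-15(17)-en-16-oic acid | C[C@@]1(O)CC[C@@H](C(C(=O)O)=C)C[C@@H]2O[C@@]2(C)CC[C@@H](OC(C)=O)[C@@](C)(O[Si](CC)(CC)CC)CC[C@H]1O[Si](CC)(CC)CC | intermediate
33 | mixed anhydride of 32 at C16 with 2,4,6-trichlorobenzoic acid | C[C@@]1(O)CC[C@@H](C(C(=O)OC(=O)c3c(Cl)cc(Cl)cc3Cl)=C)C[C@@H]2O[C@@]2(C)CC[C@@H](OC(C)=O)[C@@](C)(O[Si](CC)(CC)CC)CC[C@H]1O[Si](CC)(CC)CC | intermediate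
34 | (1R,3S,4S,7R,8S,11R,12R)-7-acetoxy-3,4-epoxy-8,11-bis(triethylsilyloxy)cembr-15(17)-en-16,12-olide | C=C1C(=O)O[C@]2(C)CC[C@@H]1C[C@@H]1O[C@@]1(C)CC[C@@H](OC(C)=O)[C@@](C)(O[Si](CC)(CC)CC)CC[C@H]2O[Si](CC)(CC)CC | intermediate
35 | (1R,3S,4S,7R,8S,11R,12R)-7-acetoxy-3,4-epoxy-8,11-dihydroxycembr-15(17)-en-16,12-olide (CNP0174704.2) | C=C1C(=O)O[C@]2(C)CC[C@@H]1C[C@@H]1O[C@@]1(C)CC[C@@H](OC(C)=O)[C@@](C)(O)CC[C@H]2O | target

**Step count.** Total: 24 steps. Longest linear sequence: 20 steps (steps 1–5 and 10–24); steps 6–9 are a four-step branch.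

**Steps most likely to fail**

Step 15. The alkenyl group may add to the wrong (Re) face of the C11 aldehyde, or to both faces, if the ligand does not override the conformation of the closing ring. The fallback sets out from aldehyde 22, which is cyclised with CrCl2 (divalent chromium) and catalytic NiCl2 (divalent nickel) in DMSO without the chiral ligand. The resulting mixture of 24 and its epimer (1R,3E,7R,8S,11S)-7-acetoxy-8-(triethylsilyloxy)cembra-3,12(20),15(17)-trien-11-ol F1 is oxidised with Dess–Martin periodinane to the cross-conjugated enone (1R,3E,7R,8S)-7-acetoxy-8-(triethylsilyloxy)cembra-3,12(20),15(17)-trien-11-one F2. Corey–Bakshi–Shibata reduction of F2 with the (S)-oxazaborolidine and catecholborane, which reads the 1,1-disubstituted alkenyl group as the large substituent, should give the 11R alcohol, and the route is rejoined at 24. The stereocentre is then set by a separate ketone reduction and no longer in the ring-closing step.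

Step 23. The activated acrylic acid may be attacked too slowly by the hindered tertiary C12 hydroxyl, so that oligomerisation, addition of the pyridine catalyst at C17 or deprotonation at C1 take over. The fallback sets out from enal 31 and bypasses acid 32. In CH2Cl2 the enal equilibrates with its seven-membered lactol, (1R,3S,4S,7R,8S,11R,12R)-7-acetoxy-3,4:12,16-diepoxy-8,11-bis(triethylsilyloxy)cembr-15(17)-en-16-ol F3 (both C16 epimers). The lactol is oxidised as it forms with PhI(OAc)2 and catalytic TEMPO, which oxidise hemiacetals but not the enal, and the route is rejoined at lactone 34.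

Step 21. The 1,1-disubstituted alkene may react slowly and unselectively with SeO2, and selenous acid may open the 3,4-epoxide. The fallback sets out from 29 and uses a Schenck ene reaction with singlet oxygen (O2, tetraphenylporphyrin, visible light, CH2Cl2). Hydrogen is taken from the methyl group of the isopropenyl unit, giving the allylic hydroperoxide (1R,3S,4S,7R,8S,11R,12R)-7-acetoxy-3,4-epoxy-16-hydroperoxy-8,11-bis(triethylsilyloxy)cembr-15(17)-en-12-ol F4. Ac2O/pyridine dehydrates this primary hydroperoxide (Kornblum–DeLaMare-type elimination) to the enal, and the route is rejoined at 31.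

**Further compounds**

F1 | step 15 | (1R,3E,7R,8S,11S)-7-acetoxy-8-(triethylsilyloxy)cembra-3,12(20),15(17)-trien-11-ol | C=C1CC[C@@H](C(C)=C)C/C=C(C)/CC[C@@H](OC(C)=O)[C@@](C)(O[Si](CC)(CC)CC)CC[C@@H]1O
F2 | step 15 | (1R,3E,7R,8S)-7-acetoxy-8-(triethylsilyloxy)cembra-3,12(20),15(17)-trien-11-one | C=C1CC[C@@H](C(C)=C)C/C=C(C)/CC[C@@H](OC(C)=O)[C@@](C)(O[Si](CC)(CC)CC)CCC1=O
F3 | step 23 | (1R,3S,4S,7R,8S,11R,12R)-7-acetoxy-3,4:12,16-diepoxy-8,11-bis(triethylsilyloxy)cembr-15(17)-en-16-ol (lactol, both C16 epimers) | C=C1C(O)O[C@]2(C)CC[C@@H]1C[C@@H]1O[C@@]1(C)CC[C@@H](OC(C)=O)[C@@](C)(O[Si](CC)(CC)CC)CC[C@H]2O[Si](CC)(CC)CC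
F4 | step 21 | (1R,3S,4S,7R,8S,11R,12R)-7-acetoxy-3,4-epoxy-16-hydroperoxy-8,11-bis(triethylsilyloxy)cembr-15(17)-en-12-ol | C[C@@]1(O)CC[C@@H](C(COO)=C)C[C@@H]2O[C@@]2(C)CC[C@@H](OC(C)=O)[C@@](C)(O[Si](CC)(CC)CC)CC[C@H]1O[Si](CC)(CC)CC
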